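## Structural features

Marchantin H (C28H24O5) is a macrocyclic bis(bibenzyl): four benzene rings closed into one 18-membered ring in the order ring A–O–ring B–CH2CH2–ring C–O–ring D–CH2CH2–ring A. Ring A is a 1,2,4-trisubstituted phenol (OH, ether oxygen ortho to it, bridge para to it), ring B a para-phenylene, ring C a catechol with four substituents in a row (bridge carbon, ether oxygen, OH, OH) and ring D a meta-phenylene. There is no stereocentre and no C=C bond outside the arenes, so no stereocentres stand next to each other and nothing has to be controlled in space. The fragile groups are the three phenols, above all the ring C catechol, which is easily oxidised and binds metals; they travel as methyl ethers until the last step. The real difficulty is twofold: the ring C–O–ring D ether, whose ring C carbon is flanked by the bridge carbon and by an oxygen-bearing carbon, and the entropically costly closure of the 18-membered ring. Ring D carries only that ether oxygen and one CH2, in a 1,3 relation, which is the pattern of O-4 and the 6-methyl carbon of 4-hydroxy-6-methyl-2-pyrone. The key step uses this: the hindered ether is made at pyrone C4 and the bridge at the pyrone methyl group, and pyrone carbons C3 to C6 then become four of the six carbons of ring D by a Diels–Alder reaction across C3 and C6, followed by loss of CO2 and of a sulfinic acid.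

## Logic of the disconnections

**21 ⇒ 20.** The three aryl O–CH3 bonds are the last to be cleaved. Methyl ethers are the smallest masks that survive strong base, 170 °C, copper and a Lewis acid at low temperature, and one reagent removes all three. The demand on the forward step is only that the two diaryl ethers outlast the Lewis acid, which diaryl ethers normally do.

**20 ⇒ 19.** The ring A carbon–oxygen bond of the A–O–B ether is cut. This is the less hindered of the two ethers: the phenol on ring B has free ortho positions and the bromide on ring A has one ortho neighbour. Cutting here opens the macrocycle to a linear bromo phenol. The forward step must favour ring closure over oligomerisation, hence low concentration, and the bromide must have survived every earlier step.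

**19 ⇒ 18 ⇒ 17.** The O–benzyl bond and then the two C–H bonds of the B–C bridge are removed. This traces the saturated bridge back to a stilbene and the free phenol back to an ether that tolerates ylide chemistry. The demand is that both the reduction and the debenzylation leave the C–Br bond intact, which rules out hydrogenation over palladium and points to diimide and a Lewis acid.

**17 ⇒ 13 + 15 (15 ⇒ 14).** The C=C bond of the B–C bridge is cut into an aryl aldehyde and a benzylic phosphonium salt. All of ring B is then a one-step fragment from 14. The olefin geometry is irrelevant because the bond is saturated next.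

**13 ⇒ 9 + 10.** Two C–C bonds of ring D are cut, those from the two unsubstituted CH carbons to the carbons that bear H (para to the bridge) and the bridge CH2CH2. CO2 is added back in the retrosynthetic sense. Ring D disappears and its oxygen and bridge carbon are recognised as O-4 and the C6 side chain of a 2-pyrone. The forward step needs a dienophile that is an acetylene equivalent, which is 10, and enough heat for cycloaddition and CO2 loss. It also needs a base so that aromatisation outruns a second cycloaddition.

**9 ⇒ 7 + 8.** The pyrone C4–O bond is cut. The hindered ether thus becomes an addition–elimination at an unhindered, strongly electrophilic sp2 carbon instead of a copper coupling of a doubly flanked phenol. The forward step asks that the phenoxide of 8 attack carbon and not the sulfonyl sulfur of 7.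

**7 ⇒ 6 ⇒ 4 + 3.** The S–O bond of the sulfonate is cut, and then the C–C bond between the pyrone CH2 and the benzylic CH2. This reduces the whole left half to the cheap pyrone 4 and a benzylic bromide. The forward alkylation must take place at the methyl carbon of the dianion 5, and the aryl bromide must not undergo halogen–metal exchange, so an amide base is used.

**3 ⇒ 2 ⇒ 1.** The benzylic C–Br bond and one C–H bond lead back to the commercial aldehyde 1. Nothing is demanded beyond standard functional group chemistry.

## Other disconnections considered

**Alternative 1:** The cut is the central C–C bond of the B–C bridge, traced back to a CH2–SO2–CH2 unit. In the forward direction the 19-membered dibenzylic sulfone A2 would be treated with KOH and CBr2F2. In situ α-bromination, episulfone formation and SO2 loss (Ramberg–Bäcklund reaction) would contract the ring to the 18-membered stilbene A1, and hydrogenation of A1 would give 20.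
- In its favour: A2 would be reached by ring closure through sulfur, a soft, metal-free substitution that is among the most dependable macrocyclisations. The contraction is intramolecular and needs no high dilution. The geometry of A1 does not matter, and the E assignment is not essential because either isomer is hydrogenated.
- Against it here: both diaryl ethers, the hindered C–O–D ether included, must already be in place, so this plan does not address the first difficulty at all. Two benzylic leaving groups, the ring closure, oxidation at sulfur, contraction and hydrogenation add about four steps after the ethers. CBr2F2 is an ozone-depleting gas of restricted availability.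
- Comparison: on structure, the chosen plan builds ring D and the hindered ether together, while this one takes ring D as a preformed phenol. On mechanism, it relies on ionic substitution and extrusion, not on a pericyclic sequence. On step economy it is longer. On the ring closure itself it is the better plan: closure through sulfur is probably more reliable than the Ullmann macrocyclisation of step 11.

**Alternative 2:** The cut is the ring A carbon–oxygen bond of the A–O–B ether, the same bond that step 11 makes. In the forward direction the seco bisphenol A4 (ring A as a 2,6-dibromophenol, ring B as a 2,6-dichlorophenol) would be oxidised with Tl(NO3)3 in methanol and the dienone reduced with Zn in acetic acid. This would give the trihalogenated macrocycle A3, which would need hydrogenolysis of three carbon–halogen bonds and demethylation of ring C.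
- In its favour: the ring closes at ambient temperature, no carbon–halogen bond has to be activated by a metal, the halogens steer the coupling to oxygen and block C–C coupling, and A3 already has the ring A phenol free.
- Against it here: four halogens must be installed and three removed, trivalent thallium is used in stoichiometric amount and is highly toxic, and oxidative macrocyclisations of this kind are usually only moderately efficient. The electron-rich ring C and ring D could be oxidised in competition. A4 still contains the hindered ether and both bridges, so the first difficulty is again left to conventional coupling.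
- Comparison: it is the equal of the chosen plan in the strategic choice of closing the macrocycle at the unhindered ether. It is the better on mildness of the ring-closing step and in not needing a C–Br bond to survive many steps for a late copper coupling. It is worse on step count (about three more), on reagent hazard and on chemoselectivity.

**Alternative 3:** The cut is the ring C carbon–oxygen bond of the hindered C–O–D ether. In the forward direction the ring D phenoxide of the seco fluoro ketone A6 (Cs2CO3, DMF, high dilution) would displace the fluoride ortho to the aryl ketone, giving the macrocyclic ketone A5. The ketone would then have to be removed to reach 20.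
- In its favour: one metal-free step forms the hindered ether and the macrocycle, intramolecular SNAr is tolerant of flanking groups on the electrophile, and the bridge ketone would arise naturally from a convergent acylation.
- Against it here: the fluorine sits between the acyl-bearing carbon and a methoxy carbon, and the para methoxy group lowers the acceptor strength of the ketone, so activation is weak. The ketone is a deoxybenzoin whose CH2 next to ring B would be deprotonated by Cs2CO3, which removes the activation and opens aldol and arylation side paths. Deleting the ketone costs about two steps.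
- Comparison: on convergence it is the better plan, since one step does the work of steps 5 and 11 and the A–O–B ether could be made early by a simple intermolecular coupling. It is the equal of the chosen plan in avoiding copper at the hindered oxygen. It is worse in placing the two hardest tasks in one late step on an advanced intermediate, whereas the chosen plan makes the hindered ether at step 5 on cheap material. The step counts are about the same once ketone removal is counted.

Key step: step 6

Remark on the chemistry: the Wittig product 17 is expected as an E/Z mixture; both isomers converge on 18, so its geometry is left open.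

Remark on the design of 9: the substitution patterns of 9 and 13 map onto rings A, C and D of the target without change, so no structural correction is needed. The aldehyde is kept free because it is non-enolisable and is the handle for ring B, and masking it would cost two steps. Its one weakness, acid-promoted cyclisation of a 2-aryloxybenzaldehyde by the sulfinic acid set free in step 6, is met by the base used there.

## Route

Step 1
Reactants: 1 3-bromo-4-methoxybenzaldehyde
Product: 2 (3-bromo-4-methoxyphenyl)methanol
Conditions: NaBH4, MeOH, 0 °C
Reagents that add atoms: none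
Why: Hydride reduction of an aryl aldehyde with NaBH4; the aryl bromide and the methyl ether are inert.

Step 2
Reactants: 2 (3-bromo-4-methoxyphenyl)methanol
Product: 3 2-bromo-4-(bromomethyl)-1-methoxybenzene
Conditions: PBr3, CH2Cl2, 0 °C to rt
Reagents that add atoms: phosphorus tribromide, BrP(Br)Br
Why: Conversion of a benzylic alcohol into the bromide through its phosphite ester (SN2 by bromide); the electron-rich benzylic position reacts fast at 0 °C and no other group is affected.

Step 3
Reactants: 4 4-hydroxy-6-methyl-2H-pyran-2-one (1.3 equiv); 3 2-bromo-4-(bromomethyl)-1-methoxybenzene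
Product: 6 6-[2-(3-bromo-4-methoxyphenyl)ethyl]-4-hydroxy-2H-pyran-2-one, via dilithiated pyrone dianion 5 (not isolated)
Conditions: LiN(iPr)2 (2.3 equiv per 4), THF/DMPU, −78 °C; then 3, −78 to 0 °C; aq. HCl
Reagents that add atoms: none
Why: Dianion alkylation: after the OH, the 6-methyl group (vinylogous to the lactone carbonyl) is deprotonated, and this more basic carbon site is alkylated by the benzylic bromide while the oxyanion stays passive. An amide base and late addition of 3 avoid bromine–lithium exchange, and the excess of 4 suppresses double alkylation.

Step 4
Reactants: 6 6-[2-(3-bromo-4-methoxyphenyl)ethyl]-4-hydroxy-2H-pyran-2-one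
Product: 7 6-[2-(3-bromo-4-methoxyphenyl)ethyl]-2-oxo-2H-pyran-4-yl 4-methylbenzenesulfonate
Conditions: TsCl, Et3N, CH2Cl2, 0 °C to rt
Reagents that add atoms: 4-methylbenzenesulfonyl chloride, Cc1ccc(cc1)S(=O)(=O)Cl
Why: O-sulfonylation of the acidic vinylogous carboxylic acid OH at C4; the product is a vinylogous mixed anhydride, activated for substitution at C4.

Step 5
Reactants: 7 6-[2-(3-bromo-4-methoxyphenyl)ethyl]-2-oxo-2H-pyran-4-yl 4-methylbenzenesulfonate; 8 2-hydroxy-3,4-dimethoxybenzaldehyde (1.2 equiv)
Product: 9 2-({6-[2-(3-bromo-4-methoxyphenyl)ethyl]-2-oxo-2H-pyran-4-yl}oxy)-3,4-dimethoxybenzaldehyde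
Conditions: K2CO3, DMF, rt to 50 °C
Reagents that add atoms: none
Why: Addition–elimination (vinylogous acyl substitution) of the phenoxide of 8 at pyrone C4 with loss of sulfonate. The phenoxide is flanked by CHO and OMe, but the carbon it attacks is a flat, unhindered and strongly electrophilic sp2 centre, and the mild carbonate base leaves the aldehyde and the lactone alone.

Step 6
Reactants: 9 2-({6-[2-(3-bromo-4-methoxyphenyl)ethyl]-2-oxo-2H-pyran-4-yl}oxy)-3,4-dimethoxybenzaldehyde; 10 phenyl vinyl sulfone (4 equiv)
Product: 13 2-{3-[2-(3-bromo-4-methoxyphenyl)ethyl]phenoxy}-3,4-dimethoxybenzaldehyde, via bridged lactone cycloadduct 11 (not isolated), via sulfonyl cyclohexadiene 12 (not isolated)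
Conditions: iPr2NEt (3 equiv), BHT (cat.), 1,2-dichlorobenzene, 170 °C, sealed tube, argon
Reagents that add atoms: none
Why: The diene of 9 (largest HOMO coefficient at C3, next to the carbon that bears the aryloxy donor) adds the electron-poor alkene 10 across C3 and C6 in a normal-demand Diels–Alder reaction, giving the bridged lactone 11 as a mixture of regio- and stereoisomers. At this temperature 11 loses CO2 by cycloreversion to the cyclohexadiene 12, and 1,2-elimination of benzenesulfinic acid (H from the CH2 next to the diene, sulfinate from the allylic carbon), promoted by the amine and driven by aromatisation, gives the benzene 13. The closest known reaction type is the Diels–Alder/decarboxylation of 2-pyrones with alkynes or with alkenes that carry a leaving group, where a vinyl sulfone acts as an acetylene equivalent. Ring D is closed by an intermolecular [4+2] cycloaddition that forms both new C–C bonds in one event; four ring carbons come from the pyrone and the two unsubstituted CH positions from 10. No stereocentre survives, since those of 11 and 12 are erased on aromatisation, so facial and endo/exo selectivity are irrelevant and both orientations of 10 converge on 13. The selectivity needed is kinetic: aromatisation of 12 must outrun a second cycloaddition of 12 with 10, which the base secures; the base also traps the sulfinic acid so that the acid-sensitive 2-aryloxybenzaldehyde does not cyclise to a xanthene. The hindered amine cannot add to pyrone C4, the aryl bromide and methyl ethers are inert, and BHT keeps 10 from polymerising.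

Step 7
Reactants: 14 1-(benzyloxy)-4-(chloromethyl)benzene
Product: 15 {[4-(benzyloxy)phenyl]methyl}triphenylphosphonium chloride
Conditions: PPh3, toluene, reflux
Reagents that add atoms: triphenylphosphine, c1ccc(cc1)P(c1ccccc1)c1ccccc1
Why: Quaternisation of a phosphine by a reactive benzylic chloride (SN2); the salt should precipitate from toluene.

Step 8
Reactants: 13 2-{3-[2-(3-bromo-4-methoxyphenyl)ethyl]phenoxy}-3,4-dimethoxybenzaldehyde; 15 {[4-(benzyloxy)phenyl]methyl}triphenylphosphonium chloride (1.3 equiv)
Product: 17 1-{2-[4-(benzyloxy)phenyl]ethenyl}-2-{3-[2-(3-bromo-4-methoxyphenyl)ethyl]phenoxy}-3,4-dimethoxybenzene (E/Z mixture), via benzylidene phosphorane ylide 16 (not isolated)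
Conditions: KOtBu, THF, 0 °C; then 13, 0 °C to rt
Reagents that add atoms: none
Why: Wittig olefination of a non-enolisable aryl aldehyde with a semi-stabilised benzylic ylide; an E/Z mixture is expected and is of no consequence, and the aryl bromide and ethers are inert to the base at this temperature.

Step 9
Reactants: 17 1-{2-[4-(benzyloxy)phenyl]ethenyl}-2-{3-[2-(3-bromo-4-methoxyphenyl)ethyl]phenoxy}-3,4-dimethoxybenzene
Product: 18 1-{2-[4-(benzyloxy)phenyl]ethyl}-2-{3-[2-(3-bromo-4-methoxyphenyl)ethyl]phenoxy}-3,4-dimethoxybenzene
Conditions: TsNHNH2 (excess, in portions), NaOAc, THF/H2O, reflux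
Reagents that add atoms: none
Why: Diimide reduction: diimide from the sulfonyl hydrazide delivers H2 to the non-polar stilbene C=C by concerted syn transfer. Unlike hydrogenation over palladium it touches neither the C–Br bond needed in step 11 nor the benzyl ether.

Step 10
Reactants: 18 1-{2-[4-(benzyloxy)phenyl]ethyl}-2-{3-[2-(3-bromo-4-methoxyphenyl)ethyl]phenoxy}-3,4-dimethoxybenzene
Product: 19 4-[2-(2-{3-[2-(3-bromo-4-methoxyphenyl)ethyl]phenoxy}-3,4-dimethoxyphenyl)ethyl]phenol
Conditions: BCl3, C6HMe5, CH2Cl2, −78 °C; then MeOH
Reagents that add atoms: none
Why: Lewis acid debenzylation of an aryl benzyl ether: BCl3 activates the ether and pentamethylbenzene takes up the benzyl cation in a Friedel–Crafts alkylation. At −78 °C the methyl ethers, the diaryl ether and the bromide should stay intact; hydrogenolysis is avoided because of the C–Br bond.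

Step 11
Reactants: 19 4-[2-(2-{3-[2-(3-bromo-4-methoxyphenyl)ethyl]phenoxy}-3,4-dimethoxyphenyl)ethyl]phenol
Product: 20 tri-O-methylmarchantin H (18-membered macrocycle with OMe on ring A and two OMe on ring C)
Conditions: CuI (50 mol %), N,N-dimethylglycine·HCl, Cs2CO3, 1,4-dioxane, 100 °C, slow addition of 19 (final 2 mM)
Reagents that add atoms: none
Why: Intramolecular Ullmann diaryl ether synthesis with monovalent copper and an amino acid ligand, closing the 18-membered ring at the less hindered ether. The ring B phenol has free ortho positions and the bromide has one ortho neighbour, they are the only phenol and the only halide in the molecule, and slow addition keeps the concentration low so that ring closure outruns oligomerisation.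

Step 12
Reactants: 20 tri-O-methylmarchantin H
Product: 21 marchantin H
Conditions: BBr3 (excess), CH2Cl2, −78 °C to rt; then H2O, work-up under argon
Reagents that add atoms: none
Why: Cleavage of the three aryl methyl ethers by BBr3 (oxygen–boron complex, SN2 attack of bromide on methyl, hydrolysis of the aryl borates); diaryl ethers are not cleaved under these conditions, and exclusion of air protects the freed catechol.

## Compound list

1 | 3-bromo-4-methoxybenzaldehyde | COc1ccc(C=O)cc1Br | starting material
2 | (3-bromo-4-methoxyphenyl)methanol | COc1ccc(CO)cc1Br | intermediate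
3 | 2-bromo-4-(bromomethyl)-1-methoxybenzene | COc1ccc(CBr)cc1Br | intermediate
4 | 4-hydroxy-6-methyl-2H-pyran-2-one | CC1=CC(O)=CC(=O)O1 | starting material
5 | dilithium salt of the O,C-dianion of 4-hydroxy-6-methyl-2H-pyran-2-one (not isolated) | [Li+].[Li+].[CH2-]C1=CC([O-])=CC(=O)O1 | intermediate
6 | 6-[2-(3-bromo-4-methoxyphenyl)ethyl]-4-hydroxy-2H-pyran-2-one | O=C1C=C(O)C=C(CCc2ccc(OC)c(Br)c2)O1 | intermediate
7 | 6-[2-(3-bromo-4-methoxyphenyl)ethyl]-2-oxo-2H-pyran-4-yl 4-methylbenzenesulfonate | Cc1ccc(cc1)S(=O)(=O)OC1=CC(=O)OC(CCc2ccc(OC)c(Br)c2)=C1 | intermediate
8 | 2-hydroxy-3,4-dimethoxybenzaldehyde | COc1ccc(C=O)c(O)c1OC | starting material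
9 | 2-({6-[2-(3-bromo-4-methoxyphenyl)ethyl]-2-oxo-2H-pyran-4-yl}oxy)-3,4-dimethoxybenzaldehyde | O=C1C=C(Oc2c(OC)c(OC)ccc2C=O)C=C(CCc2ccc(OC)c(Br)c2)O1 | intermediate
10 | phenyl vinyl sulfone | C=CS(=O)(=O)c1ccccc1 | starting material
11 | 1-[2-(3-bromo-4-methoxyphenyl)ethyl]-5-(6-formyl-2,3-dimethoxyphenoxy)-7-(phenylsulfonyl)-2-oxabicyclo[2.2.2]oct-5-en-3-one (expected major regioisomer, mixture of stereoisomers, not isolated) | O=C1OC2(CCc3ccc(OC)c(Br)c3)C(S(=O)(=O)c3ccccc3)CC1C(Oc1c(OC)c(OC)ccc1C=O)=C2 | intermediate
12 | 2-({5-[2-(3-bromo-4-methoxyphenyl)ethyl]-4-(phenylsulfonyl)cyclohexa-1,5-dien-1-yl}oxy)-3,4-dimethoxybenzaldehyde (racemic, not isolated) | O=Cc1ccc(OC)c(OC)c1OC1=CCC(S(=O)(=O)c2ccccc2)C(CCc2ccc(OC)c(Br)c2)=C1 | intermediate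
13 | 2-{3-[2-(3-bromo-4-methoxyphenyl)ethyl]phenoxy}-3,4-dimethoxybenzaldehyde | O=Cc1ccc(OC)c(OC)c1Oc1cccc(c1)CCc1ccc(OC)c(Br)c1 | intermediate
14 | 1-(benzyloxy)-4-(chloromethyl)benzene | ClCc1ccc(OCc2ccccc2)cc1 | starting material
15 | {[4-(benzyloxy)phenyl]methyl}triphenylphosphonium chloride | [Cl-].c1ccc(cc1)COc1ccc(C[P+](c2ccccc2)(c2ccccc2)c2ccccc2)cc1 | intermediate
16 | {[4-(benzyloxy)phenyl]methylidene}triphenylphosphorane (not isolated) | c1ccc(COc2ccc(C=P(c3ccccc3)(c3ccccc3)c3ccccc3)cc2)cc1 | intermediate
17 | 1-{2-[4-(benzyloxy)phenyl]ethenyl}-2-{3-[2-(3-bromo-4-methoxyphenyl)ethyl]phenoxy}-3,4-dimethoxybenzene (E/Z mixture) | COc1ccc(C=Cc2ccc(OCc3ccccc3)cc2)c(Oc2cccc(CCc3ccc(OC)c(Br)c3)c2)c1OC | intermediate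
18 | 1-{2-[4-(benzyloxy)phenyl]ethyl}-2-{3-[2-(3-bromo-4-methoxyphenyl)ethyl]phenoxy}-3,4-dimethoxybenzene | COc1ccc(CCc2ccc(OCc3ccccc3)cc2)c(Oc2cccc(CCc3ccc(OC)c(Br)c3)c2)c1OC | intermediate
19 | 4-[2-(2-{3-[2-(3-bromo-4-methoxyphenyl)ethyl]phenoxy}-3,4-dimethoxyphenyl)ethyl]phenol | COc1ccc(CCc2ccc(O)cc2)c(Oc2cccc(CCc3ccc(OC)c(Br)c3)c2)c1OC | intermediate
20 | tri-O-methylmarchantin H | COc1ccc2cc1Oc1ccc(cc1)CCc1ccc(OC)c(OC)c1Oc1cccc(c1)CC2 | intermediate
21 | marchantin H | Oc1ccc2cc1Oc1ccc(cc1)CCc1ccc(O)c(O)c1Oc1cccc(c1)CC2 | target

## Step count and risks

Total step count: 12. Longest linear sequence: 11 steps (steps 1 to 6 and 8 to 12); step 7 is a one-step side branch.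

**Step 6 (key step).** The most likely failure is a cycloaddition too slow to compete with thermal decay, because a 4-aryloxy-6-alkyl-2-pyrone is a stabilised, reluctant diene. Further risks are a second cycloaddition of 12 before it aromatises, consumption of 10 by polymerisation or by addition of the liberated sulfinate, and displacement of the aryloxy group from pyrone C4 by sulfinate. The fallback abandons the pyrone, sets out from 3 and comes back at 13. Compound 3 is quaternised with PPh3 to [(3-bromo-4-methoxyphenyl)methyl]triphenylphosphonium bromide F1. A Wittig reaction of F1 with 3-hydroxybenzaldehyde (KOtBu, 2.2 equiv, THF) gives 3-[2-(3-bromo-4-methoxyphenyl)ethenyl]phenol F2 as an E/Z mixture. Diimide reduction as in step 9 gives 3-[2-(3-bromo-4-methoxyphenyl)ethyl]phenol F3. Nucleophilic aromatic substitution of the unhindered phenoxide of F3 on commercial 2-fluoro-3,4-dimethoxybenzaldehyde (K2CO3, DMA, 140 °C), whose fluoride is activated by the ortho aldehyde, gives 13.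

**Step 11.** The most likely failure is intermolecular coupling to dimers and oligomers, or hydrodebromination, because closure of an 18-membered ring is slow and the bromide is electron-rich. The fallback closes the ring at the B–C bridge instead, sets out from 13 and comes back at 20. Intermolecular Ullmann coupling of 13 with 4-(hydroxymethyl)phenol (CuI, picolinic acid, K3PO4, DMSO, 90 °C; selective for the phenol, run concentrated) gives 2-[3-(2-{3-[4-(hydroxymethyl)phenoxy]-4-methoxyphenyl}ethyl)phenoxy]-3,4-dimethoxybenzaldehyde F4. Treatment with PPh3·HBr in refluxing MeCN gives the formyl phosphonium bromide F5. Intramolecular Wittig reaction under high dilution (NaOMe, CH2Cl2/MeOH, rt) gives the macrocyclic stilbene F6 as an E/Z mixture. Hydrogenation (H2, Pd/C, EtOAc), now free of any C–Br bond, gives 20.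

**Step 5.** The most likely failure is attack of the phenoxide at the sulfonyl sulfur instead of at C4, which transfers the sulfonyl group to 8 and returns 6. A second risk is opening of the pyrone ring by adventitious hydroxide. The fallback removes the sulfonyl centre, sets out from 6 and comes back at 9. Compound 6 is converted with Bu4NBr and P2O5 in toluene at 100 °C into 4-bromo-6-[2-(3-bromo-4-methoxyphenyl)ethyl]-2H-pyran-2-one F7. Addition–elimination of 8 on this vinylogous acyl bromide (K2CO3, DMF) gives 9.

**Step 3.** The most likely failure is incomplete formation or poor solubility of the dianion, leading to O-alkylation, double alkylation or recovered 3. The fallback assembles the pyrone from an open chain, sets out from 3 and comes back at 6. Alkylation of the lithium enolate of N-methoxy-N-methylacetamide with 3 (LiN(iPr)2, THF, −78 °C) gives 3-(3-bromo-4-methoxyphenyl)-N-methoxy-N-methylpropanamide F8. Acylation of the dianion of methyl acetoacetate (NaH, then n-BuLi, THF, 0 °C) with F8 gives methyl 7-(3-bromo-4-methoxyphenyl)-3,5-dioxoheptanoate F9. Lactonisation of its enol onto the ester (DBU, toluene, reflux) gives 6.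

## Further compounds

F1 | step 6 | [(3-bromo-4-methoxyphenyl)methyl]triphenylphosphonium bromide | COc1ccc(C[P+](c2ccccc2)(c2ccccc2)c2ccccc2)cc1Br.[Br-]
F2 | step 6 | 3-[2-(3-bromo-4-methoxyphenyl)ethenyl]phenol (E/Z mixture) | COc1ccc(C=Cc2cccc(O)c2)cc1Br
F3 | step 6 | 3-[2-(3-bromo-4-methoxyphenyl)ethyl]phenol | COc1ccc(CCc2cccc(O)c2)cc1Br
F4 | step 11 | 2-[3-(2-{3-[4-(hydroxymethyl)phenoxy]-4-methoxyphenyl}ethyl)phenoxy]-3,4-dimethoxybenzaldehyde | O=Cc1ccc(OC)c(OC)c1Oc1cccc(c1)CCc1ccc(OC)c(Oc2ccc(CO)cc2)c1
F5 | step 11 | {[4-(5-{2-[3-(6-formyl-2,3-dimethoxyphenoxy)phenyl]ethyl}-2-methoxyphenoxy)phenyl]methyl}triphenylphosphonium bromide | O=Cc1ccc(OC)c(OC)c1Oc1cccc(c1)CCc1ccc(OC)c(Oc2ccc(C[P+](c3ccccc3)(c3ccccc3)c3ccccc3)cc2)c1.[Br-]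
F6 | step 11 | 18-membered macrocyclic stilbene, tri-O-methyl, C=C in the ring B–ring C bridge (E/Z mixture) | COc1ccc2cc1Oc1ccc(cc1)C=Cc1ccc(OC)c(OC)c1Oc1cccc(c1)CC2
F7 | step 5 | 4-bromo-6-[2-(3-bromo-4-methoxyphenyl)ethyl]-2H-pyran-2-one | O=C1C=C(Br)C=C(CCc2ccc(OC)c(Br)c2)O1
F8 | step 3 | 3-(3-bromo-4-methoxyphenyl)-N-methoxy-N-methylpropanamide | CON(C)C(=O)CCc1ccc(OC)c(Br)c1
F9 | step 3 | methyl 7-(3-bromo-4-methoxyphenyl)-3,5-dioxoheptanoate | COC(=O)CC(=O)CC(=O)CCc1ccc(OC)c(Br)c1
A1 | alternative 1 | 18-membered macrocyclic E-stilbene, tri-O-methyl, C=C in the ring B–ring C bridge | COc1ccc2cc1Oc1ccc(cc1)/C=C/c1ccc(OC)c(OC)c1Oc1cccc(c1)CC2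
A2 | alternative 1 | 19-membered dibenzylic sulfone, tri-O-methyl, CH2–SO2–CH2 between ring B and ring C | COc1ccc2cc1Oc1ccc(cc1)CS(=O)(=O)Cc1ccc(OC)c(OC)c1Oc1cccc(c1)CC2
A3 | alternative 2 | trihalogenated macrocycle (Br on ring A, two Cl on ring B, ring C as dimethyl ether) | Oc1c(Br)cc2cc1Oc1c(Cl)cc(cc1Cl)CCc1ccc(OC)c(OC)c1Oc1cccc(c1)CC2
A4 | alternative 2 | seco bisphenol: 2,6-dibromo-4-{2-[3-(6-{2-[3,5-dichloro-4-hydroxyphenyl]ethyl}-2,3-dimethoxyphenoxy)phenyl]ethyl}phenol | Oc1c(Br)cc(cc1Br)CCc1cccc(c1)Oc1c(OC)c(OC)ccc1CCc1cc(Cl)c(O)c(Cl)c1
A5 | alternative 3 | macrocyclic ketone, tri-O-methyl, C=O on the bridge carbon attached to ring C | COc1ccc2cc1Oc1ccc(cc1)CC(=O)c1ccc(OC)c(OC)c1Oc1cccc(c1)CC2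
A6 | alternative 3 | seco fluoro ketone: 1-(2-fluoro-3,4-dimethoxyphenyl)-2-[4-(5-{2-[3-hydroxyphenyl]ethyl}-2-methoxyphenoxy)phenyl]ethanone | Oc1cccc(c1)CCc1ccc(OC)c(c1)Oc1ccc(cc1)CC(=O)c1ccc(OC)c(OC)c1F
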